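Everything rests on the C4′–C5′ bond, between the first methyl-bearing alkene carbon of the side chain and the following CH2. The pyran oxygen O1 lies five bonds from C4′ (O1–C2–C1′–C2′–C3′=C4′), so C4′ is held as the enol-ether carbon of a 3,4-dihydro-2H-pyran made from (R)-linalool, with O1 as leaving group. In one operation the cuprate of the C36 homoallyl chain undergoes a 1,2-metallate rearrangement that forms C4′–C5′, opens this temporary ring, sets the (E)-C3′=C4′ geometry, accepts the C4′ methyl from MeI and frees O1 on (R)-C2. Heck arylation, E-to-Z isomerisation and C–O coupling then close the chromene.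

Key step: step 14

Remark: all-E-heptaprenol is not taken to be a catalogue chemical, so its C35 chain is built from (2E,6E)-farnesyl acetate and (2E,6E,10E)-geranylgeraniol; side-chain locants count from C1′, the CH2 on C2, and C2 of the target is (R), as in commercial (R)-(−)-linalool.

Step 1
Reactants: 1 (R)-(−)-linalool [(3R)-3,7-dimethylocta-1,6-dien-3-ol]
Product: 2 (5R)-5-ethenyl-5-methyloxolan-2-ol (lactol of the γ-hydroxy aldehyde; both anomers)
Conditions: O3 (1 equiv.), CH2Cl2, −78 °C; then Me2S, −78 °C to rt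
Reagents that add atoms: ozone [O-][O+]=O
Why: Ozonolysis with reductive work-up cleaves the electron-rich trisubstituted alkene much faster than the monosubstituted vinyl group, and the γ-hydroxy aldehyde closes to the lactol; the tertiary carbinol centre is untouched and the new anomeric centre is erased in step 2.

Step 2
Reactants: 2 (5R)-5-ethenyl-5-methyloxolan-2-ol
Product: 3 (3R)-3-methylhept-1-en-6-yn-3-ol
Conditions: dimethyl (1-diazo-2-oxopropyl)phosphonate, K2CO3, MeOH, 0 °C to rt
Reagents that add atoms: dimethyl (1-diazo-2-oxopropyl)phosphonate CC(=O)C(=[N+]=[N-])P(=O)(OC)OC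
Why: Ohira–Bestmann (Seyferth–Gilbert) homologation converts the open aldehyde form of the lactol into the terminal alkyne and so adds the carbon that becomes C4′.

Step 3
Reactants: 3 (3R)-3-methylhept-1-en-6-yn-3-ol
Product: 4 (2R)-2-ethenyl-2-methyl-3,4-dihydro-2H-pyran
Conditions: W(CO)6 (15 mol%), Et3N, THF, hν (350 nm), 55 °C
Reagents that add atoms: none
Why: Tungsten-catalysed alkynol cycloisomerisation through a tungsten vinylidene should give the six-membered endocyclic enol ether (6-endo mode), in which the tertiary oxygen, the future O1, is bonded to the future C4′.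

Step 4
Reactants: 5 (2E,6E)-farnesyl acetate
Product: 6 (2E,6E,10E)-12-hydroxy-3,7,11-trimethyldodeca-2,6,10-trien-1-yl acetate
Conditions: SeO2 (10 mol%), t-BuOOH, salicylic acid (10 mol%), CH2Cl2, rt
Reagents that add atoms: tert-butyl hydroperoxide CC(C)(C)OO; selenium dioxide O=[Se]=O (catalytic oxygen carrier)
Why: Selenium dioxide-catalysed allylic oxidation (ene reaction followed by [2,3]-sigmatropic shift) attacks the most electron-rich terminal alkene at its (E)-methyl group and spares the acetate-deactivated C2=C3 alkene, giving the (E)-allylic alcohol.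

Step 5
Reactants: 6 (2E,6E,10E)-12-hydroxy-3,7,11-trimethyldodeca-2,6,10-trien-1-yl acetate
Product: 7 (2E,6E,10E)-12-bromo-3,7,11-trimethyldodeca-2,6,10-trien-1-yl acetate
Conditions: CBr4, PPh3, CH2Cl2, 0 °C
Reagents that add atoms: carbon tetrabromide BrC(Br)(Br)Br
Why: Appel bromination converts the primary allylic alcohol into the bromide under neutral conditions without allylic transposition or loss of the acetate.

Step 6
Reactants: 8 (2E,6E,10E)-geranylgeraniol
Product: 10 geranylgeranyl phenyl sulfone ([(2E,6E,10E)-3,7,11,15-tetramethylhexadeca-2,6,10,14-tetraen-1-yl]sulfonylbenzene), via geranylgeranyl bromide 9 (not isolated)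
Conditions: PBr3, Et2O, 0 °C; then PhSO2Na, DMF, rt
Reagents that add atoms: sodium benzenesulfinate [Na+].[O-]S(=O)c1ccccc1; phosphorus tribromide BrP(Br)Br (bromine of 9 only)
Why: Phosphorus tribromide gives the primary allylic bromide with the alkene geometry intact, and benzenesulfinate displaces it through sulfur in an SN2 reaction to give the allylic sulfone.

Step 7
Reactants: 10 geranylgeranyl phenyl sulfone; 7 (2E,6E,10E)-12-bromo-3,7,11-trimethyldodeca-2,6,10-trien-1-yl acetate
Product: 11 (2E,6E,10E,14E,18E,22E)-3,7,11,15,19,23,27-heptamethyl-13-(phenylsulfonyl)octacosa-2,6,10,14,18,22,26-heptaen-1-yl acetate (racemic at C13)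
Conditions: t-BuOK, THF/DMF, −40 °C; then 7, −40 to 0 °C
Reagents that add atoms: none
Why: Biellmann-type head-to-tail coupling, in which the sulfone-stabilised allylic carbanion is alkylated at its α-carbon by the allylic bromide faster than it attacks the acetate; the sulfone-bearing carbon forms as a racemate and is erased in step 8.

Step 8
Reactants: 11 the C35 sulfone acetate
Product: 12 all-E-heptaprenol [(2E,6E,10E,14E,18E,22E)-3,7,11,15,19,23,27-heptamethyloctacosa-2,6,10,14,18,22,26-heptaen-1-ol]
Conditions: Pd(dppp)Cl2 (5 mol%), LiBHEt3 (4 equiv.), THF, 0 °C to rt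
Reagents that add atoms: none
Why: Palladium-catalysed reductive desulfonylation through a π-allyl complex delivers hydride to the less substituted terminus, which keeps the position and (E) geometry of the alkene, while the same hydride reagent cleaves the acetate.

Step 9
Reactants: 12 all-E-heptaprenol
Product: 14 homoheptaprenyl phenyl sulfide ({[(3E,7E,11E,15E,19E,23E)-4,8,12,16,20,24,28-heptamethylnonacosa-3,7,11,15,19,23,27-heptaen-1-yl]sulfanyl}benzene), via heptaprenyl bromide 13 (not isolated)
Conditions: PBr3, Et2O, 0 °C; then PhSCH2Li (from PhSMe, n-BuLi, DABCO, THF, 0 °C), −78 °C to rt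
Reagents that add atoms: thioanisole CSc1ccccc1; phosphorus tribromide BrP(Br)Br (bromine of 13 only)
Why: SN2 alkylation of (phenylsulfanyl)methyllithium by the primary allylic bromide is a one-carbon homologation that installs the future C5′ as a sulfur-bearing CH2 group.

Step 10
Reactants: 14 homoheptaprenyl phenyl sulfide
Product: 15 homoheptaprenyl iodide [(3E,7E,11E,15E,19E,23E)-1-iodo-4,8,12,16,20,24,28-heptamethylnonacosa-3,7,11,15,19,23,27-heptaene]
Conditions: MeI (excess), NaI, DMF, 70 °C (sealed vessel)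
Reagents that add atoms: methyl iodide CI; sodium iodide [Na+].[I-]
Why: Sulfide-to-iodide exchange, in which S-methylation gives a sulfonium salt that iodide opens at the primary carbon with release of thioanisole.

Step 11
Reactants: 16 2,3-dimethylhydroquinone (2,3-dimethylbenzene-1,4-diol)
Product: 17 4-hydroxy-2,3-dimethylphenyl pivalate
Conditions: PivCl (1.0 equiv.), pyridine, CH2Cl2, −20 °C to rt
Reagents that add atoms: pivaloyl chloride CC(C)(C)C(Cl)=O
Why: Monoacylation of a symmetric hydroquinone with one equivalent of acid chloride, the first ester group deactivating the second hydroxyl; diester and diol are separated and recycled.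

Step 12
Reactants: 17 4-hydroxy-2,3-dimethylphenyl pivalate
Product: 18 4-hydroxy-5-iodo-2,3-dimethylphenyl pivalate
Conditions: NIS, CF3CO2H (cat.), MeCN, 0 °C to rt
Reagents that add atoms: N-iodosuccinimide O=C1CCC(=O)N1I
Why: Electrophilic aromatic iodination should go ortho to the free hydroxyl, the only strongly activated open position, because the para position is occupied and the pivaloyloxy group activates far less.

Step 13
Reactants: 18 4-hydroxy-5-iodo-2,3-dimethylphenyl pivalate
Product: 19 5-iodo-2,3-dimethyl-4-(trifluoromethylsulfonyloxy)phenyl pivalate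
Conditions: Tf2O, pyridine, CH2Cl2, 0 °C
Reagents that add atoms: trifluoromethanesulfonic anhydride O=S(=O)(OS(=O)(=O)C(F)(F)F)C(F)(F)F
Why: O-Sulfonylation of the phenol gives the aryl triflate that later serves as the leaving group on C8a.

Step 14
Reactants: 15 homoheptaprenyl iodide; 4 (2R)-2-ethenyl-2-methyl-3,4-dihydro-2H-pyran
Product: 24 (3R,6E,10E,14E,18E,22E,26E,30E)-3,7,11,15,19,23,27,31,35-nonamethylhexatriaconta-1,6,10,14,18,22,26,30,34-nonaen-3-ol, via homoheptaprenyllithium 20 (not isolated), via 6-lithiodihydropyran 21 (not isolated), via mixed lithium cuprate 22 (not isolated), via ring-opened alkenylcopper alkoxide 23 (not isolated)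
Conditions: 15, t-BuLi (2.1 equiv.), Et2O/pentane, −78 °C; CuBr·SMe2 (1.0 equiv.), −78 to −40 °C; 21 (2.2 equiv., from 4 and t-BuLi, THF, −78 to 0 °C); −40 °C to rt; MeI (excess), 0 °C to rt
Reagents that add atoms: methyl iodide CI; tert-butyllithium [Li]C(C)(C)C (lithium of 20 to 23 only); CuBr·SMe2 CSC.Br[Cu] (copper of 22 and 23 only)
Why: Iodine–lithium exchange gives the homoallylic lithium 20, which with CuBr·SMe2 and the α-lithiated enol ether 21 forms the mixed cuprate 22 (a second equivalent of 21 serves as non-migrating ligand); on warming, the alkyl ligand shifts from copper to C6 of the dihydropyran, the future C4′, anti to the ring C6–O1 bond, which breaks. This is the 1,2-metallate rearrangement of an α-alkoxyalkenyl cuprate, the closest known case being the dihydrofuran-based synthesis of trisubstituted homoallylic alcohols in isoprenoid chains. The shift inverts the alkenyl carbon, so the new chain lies trans to C2′, and methyl iodide then alkylates the alkenylcopper 23 with retention, which together should give the (E)-C3′=C4′ alkene. No ring is closed, since the dihydropyran is opened and O1 is released as the tertiary alkoxide. No stereocentre is formed, and C2 keeps the (R) configuration of linalool because none of its bonds is touched. The step needs migration of the sp3 alkyl and not of the alkenyl ligand, and no attack on the allylic C2–O1 bond; the higher migratory aptitude of a primary alkyl group and the inertness of unactivated allylic ethers toward cuprates should secure both.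

Step 15
Reactants: 24 the (3R)-tertiary allylic alcohol; 19 5-iodo-2,3-dimethyl-4-(trifluoromethylsulfonyloxy)phenyl pivalate
Product: 25 5-[(1E,3R,6E,10E,14E,18E,22E,26E,30E)-3-hydroxy-3,7,11,15,19,23,27,31,35-nonamethylhexatriaconta-1,6,10,14,18,22,26,30,34-nonaen-1-yl]-2,3-dimethyl-4-(trifluoromethylsulfonyloxy)phenyl pivalate
Conditions: Pd(OAc)2 (5 mol%), n-Bu4NCl, NaHCO3, DMF/THF, 60 °C
Reagents that add atoms: none
Why: Mizoroki–Heck arylation under ligand-free phase-transfer conditions, in which zerovalent palladium inserts into the C–I bond in preference to the C–OTf bond, the aryl group adds to the terminal carbon of the only monosubstituted alkene and β-hydride elimination gives the (E)-styrene, the tertiary carbinol carbon having no hydrogen to lose.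

Step 16
Reactants: 25 the (1E)-styrene
Product: 26 5-[(1Z,3R,6E,10E,14E,18E,22E,26E,30E)-3-hydroxy-3,7,11,15,19,23,27,31,35-nonamethylhexatriaconta-1,6,10,14,18,22,26,30,34-nonaen-1-yl]-2,3-dimethyl-4-(trifluoromethylsulfonyloxy)phenyl pivalate
Conditions: fac-Ir(ppy)3 (1 mol%), THF, 450 nm LEDs, rt
Reagents that add atoms: none
Why: Triplet-sensitised contra-thermodynamic E-to-Z isomerisation of a styrene, in which the planar (E)-isomer accepts energy from excited Ir(ppy)3 while the twisted (Z)-isomer, deconjugated by the ortho-triflate and the tertiary carbinol, should not and accumulates; the isolated trisubstituted alkenes lie too high in triplet energy to be sensitised.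

Step 17
Reactants: 26 the (1Z)-styrene
Product: 27 (2R)-2,7,8-trimethyl-2-[(3E,7E,11E,15E,19E,23E,27E)-4,8,12,16,20,24,28,32-octamethyltritriaconta-3,7,11,15,19,23,27,31-octaen-1-yl]-2H-chromen-6-yl pivalate
Conditions: Pd2(dba)3 (2.5 mol%), t-BuXPhos (6 mol%), K3PO4, toluene, 80 °C
Reagents that add atoms: none
Why: Intramolecular Buchwald–Hartwig etherification (oxidative addition of zerovalent palladium into the aryl triflate, alkoxide binding, C–O reductive elimination) closes the six-membered pyran ring; the tertiary alkoxide has no β-hydrogen and no bond at C2 is broken, so the (R) configuration is kept.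

Step 18
Reactants: 27 the chromenyl pivalate
Product: 28 plastochromenol-8 [(2R)-2,7,8-trimethyl-2-[(3E,7E,11E,15E,19E,23E,27E)-4,8,12,16,20,24,28,32-octamethyltritriaconta-3,7,11,15,19,23,27,31-octaen-1-yl]-2H-chromen-6-ol]
Conditions: K2CO3, MeOH/THF (degassed), rt
Reagents that add atoms: none
Why: Base-catalysed transesterification of the aryl pivalate with methanol frees the phenol under conditions that leave the chromene and the polyene untouched.

Compound list

1 | (R)-(−)-linalool, (3R)-3,7-dimethylocta-1,6-dien-3-ol | CC(C)=CCC[C@@](C)(O)C=C | starting material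
2 | (5R)-5-ethenyl-5-methyloxolan-2-ol (both anomers) | OC1CC[C@@](C)(O1)C=C | intermediate
3 | (3R)-3-methylhept-1-en-6-yn-3-ol | C#CCC[C@@](C)(O)C=C | intermediate
4 | (2R)-2-ethenyl-2-methyl-3,4-dihydro-2H-pyran | C1=CCC[C@@](C)(O1)C=C | intermediate
5 | (2E,6E)-farnesyl acetate | CC(C)=CCC/C(C)=C/CC/C(C)=C/COC(C)=O | starting material
6 | (2E,6E,10E)-12-hydroxy-3,7,11-trimethyldodeca-2,6,10-trien-1-yl acetate | OC/C(C)=C/CC/C(C)=C/CC/C(C)=C/COC(C)=O | intermediate
7 | (2E,6E,10E)-12-bromo-3,7,11-trimethyldodeca-2,6,10-trien-1-yl acetate | BrC/C(C)=C/CC/C(C)=C/CC/C(C)=C/COC(C)=O | intermediate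
8 | (2E,6E,10E)-geranylgeraniol | CC(C)=CCC/C(C)=C/CC/C(C)=C/CC/C(C)=C/CO | starting material
9 | (2E,6E,10E)-geranylgeranyl bromide | CC(C)=CCC/C(C)=C/CC/C(C)=C/CC/C(C)=C/CBr | intermediate (not isolated)
10 | (2E,6E,10E)-geranylgeranyl phenyl sulfone | CC(C)=CCC/C(C)=C/CC/C(C)=C/CC/C(C)=C/CS(=O)(=O)c1ccccc1 | intermediate
11 | (2E,6E,10E,14E,18E,22E)-3,7,11,15,19,23,27-heptamethyl-13-(phenylsulfonyl)octacosa-2,6,10,14,18,22,26-heptaen-1-yl acetate (racemic at C13) | CC(C)=CCC/C(C)=C/CC/C(C)=C/CC/C(C)=C/C(S(=O)(=O)c1ccccc1)C/C(C)=C/CC/C(C)=C/CC/C(C)=C/COC(C)=O | intermediate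
12 | all-E-heptaprenol | CC(C)=CCC/C(C)=C/CC/C(C)=C/CC/C(C)=C/CC/C(C)=C/CC/C(C)=C/CC/C(C)=C/CO | intermediate
13 | all-E-heptaprenyl bromide | CC(C)=CCC/C(C)=C/CC/C(C)=C/CC/C(C)=C/CC/C(C)=C/CC/C(C)=C/CC/C(C)=C/CBr | intermediate (not isolated)
14 | homoheptaprenyl phenyl sulfide (all-E) | CC(C)=CCC/C(C)=C/CC/C(C)=C/CC/C(C)=C/CC/C(C)=C/CC/C(C)=C/CC/C(C)=C/CCSc1ccccc1 | intermediate
15 | homoheptaprenyl iodide (all-E) | CC(C)=CCC/C(C)=C/CC/C(C)=C/CC/C(C)=C/CC/C(C)=C/CC/C(C)=C/CC/C(C)=C/CCI | intermediate
16 | 2,3-dimethylhydroquinone | Cc1c(C)c(O)ccc1O | starting material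
17 | 4-hydroxy-2,3-dimethylphenyl pivalate | Cc1c(C)c(OC(=O)C(C)(C)C)ccc1O | intermediate
18 | 4-hydroxy-5-iodo-2,3-dimethylphenyl pivalate | Cc1c(C)c(OC(=O)C(C)(C)C)cc(I)c1O | intermediate
19 | 5-iodo-2,3-dimethyl-4-(trifluoromethylsulfonyloxy)phenyl pivalate | Cc1c(C)c(OC(=O)C(C)(C)C)cc(I)c1OS(=O)(=O)C(F)(F)F | intermediate
20 | homoheptaprenyllithium (all-E) | CC(C)=CCC/C(C)=C/CC/C(C)=C/CC/C(C)=C/CC/C(C)=C/CC/C(C)=C/CC/C(C)=C/CC[Li] | intermediate (not isolated)
21 | (2R)-2-ethenyl-6-lithio-2-methyl-3,4-dihydro-2H-pyran | [Li]C1=CCC[C@@](C)(O1)C=C | intermediate (not isolated)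
22 | lithium (homoheptaprenyl)[(2R)-2-ethenyl-2-methyl-3,4-dihydro-2H-pyran-6-yl]cuprate (second equivalent of 21 not drawn) | [Li+].CC(C)=CCC/C(C)=C/CC/C(C)=C/CC/C(C)=C/CC/C(C)=C/CC/C(C)=C/CC/C(C)=C/CC[Cu-]C1=CCC[C@@](C)(O1)C=C | intermediate (not isolated)
23 | ring-opened (6Z)-7-cuprio lithium alkoxide of the C44 nonaenol (spectator ligand on copper not drawn) | CC(C)=CCC/C(C)=C/CC/C(C)=C/CC/C(C)=C/CC/C(C)=C/CC/C(C)=C/CC/C(C)=C/CC/C([Cu])=C/CC[C@@](C)(O[Li])C=C | intermediate (not isolated)
24 | (3R,6E,10E,14E,18E,22E,26E,30E)-3,7,11,15,19,23,27,31,35-nonamethylhexatriaconta-1,6,10,14,18,22,26,30,34-nonaen-3-ol | CC(C)=CCC/C(C)=C/CC/C(C)=C/CC/C(C)=C/CC/C(C)=C/CC/C(C)=C/CC/C(C)=C/CC/C(C)=C/CC[C@@](C)(O)C=C | intermediate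
25 | 5-[(1E,3R,6E,10E,14E,18E,22E,26E,30E)-3-hydroxy-3,7,11,15,19,23,27,31,35-nonamethylhexatriaconta-1,6,10,14,18,22,26,30,34-nonaen-1-yl]-2,3-dimethyl-4-(trifluoromethylsulfonyloxy)phenyl pivalate | CC(C)=CCC/C(C)=C/CC/C(C)=C/CC/C(C)=C/CC/C(C)=C/CC/C(C)=C/CC/C(C)=C/CC/C(C)=C/CC[C@@](C)(O)/C=C/c1cc(OC(=O)C(C)(C)C)c(C)c(C)c1OS(=O)(=O)C(F)(F)F | intermediate
26 | (1Z) isomer of 25 | CC(C)=CCC/C(C)=C/CC/C(C)=C/CC/C(C)=C/CC/C(C)=C/CC/C(C)=C/CC/C(C)=C/CC/C(C)=C/CC[C@@](C)(O)/C=C\c1cc(OC(=O)C(C)(C)C)c(C)c(C)c1OS(=O)(=O)C(F)(F)F | intermediate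
27 | (2R)-2,7,8-trimethyl-2-[(3E,7E,11E,15E,19E,23E,27E)-4,8,12,16,20,24,28,32-octamethyltritriaconta-3,7,11,15,19,23,27,31-octaen-1-yl]-2H-chromen-6-yl pivalate | CC(C)=CCC/C(C)=C/CC/C(C)=C/CC/C(C)=C/CC/C(C)=C/CC/C(C)=C/CC/C(C)=C/CC/C(C)=C/CC[C@]1(C)C=Cc2cc(OC(=O)C(C)(C)C)c(C)c(C)c2O1 | intermediate
28 | plastochromenol-8, (2R)-2,7,8-trimethyl-2-[(3E,7E,11E,15E,19E,23E,27E)-4,8,12,16,20,24,28,32-octamethyltritriaconta-3,7,11,15,19,23,27,31-octaen-1-yl]-2H-chromen-6-ol | CC(C)=CCC/C(C)=C/CC/C(C)=C/CC/C(C)=C/CC/C(C)=C/CC/C(C)=C/CC/C(C)=C/CC/C(C)=C/CC[C@]1(C)C=Cc2cc(O)c(C)c(C)c2O1 | target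

Total step count: 18. Longest linear sequence: 11 steps (steps 4, 5, 7, 8, 9, 10, 14, 15, 16, 17, 18).

Steps most likely to fail

1. Step 14. The six-membered α-alkoxyalkenyl cuprate may rearrange too slowly, so that ligand scrambling, protonation, or transfer of the alkenyl instead of the alkyl ligand competes; C-methylation of the alkenylcopper may also stall. The fallback sets out from 2 and 15 and comes back at 24, making the same C4′–C5′ bond by cross-coupling. Ramirez dibromo-olefination of the open aldehyde form of 2 (CBr4, PPh3, Zn, CH2Cl2) would give (3R)-7,7-dibromo-3-methylhepta-1,6-dien-3-ol F1. Zinc insertion into 15 (Zn dust, LiCl, THF) would give homoheptaprenylzinc iodide F2. Negishi coupling of F1 and F2 with Pd(DPEphos)Cl2 should replace only the bromine trans to the chain and give the (6Z)-7-bromo-nonaenol F3. Methylation of F3 with Me2Zn and Pd(t-Bu3P)2, with retention, would give 24.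

2. Step 17. C–O reductive elimination from the electron-rich, doubly ortho-substituted arylpalladium alkoxide may be slow, so that S–O cleavage of the triflate or hydrodetriflation overtakes ring closure. The fallback runs from 26 to 27 and uses copper after a change of leaving group. Ruthenium-catalysed triflate-to-iodide exchange ([Cp*Ru(MeCN)3]OTf, NaI, 1,3-dimethylimidazolidin-2-one, 100 °C) would give the (1Z)-aryl iodide F4. Ullmann etherification (CuI, 3,4,7,8-tetramethyl-1,10-phenanthroline, Cs2CO3, toluene, 110 °C) would then close F4 to 27.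

3. Step 3. The tungsten vinylidene may be intercepted by the neighbouring alkene, or the volatile, acid-labile enol ether may be lost on isolation. The fallback runs from 2 to 4 and builds the ring by acetalisation and elimination instead of cycloisomerisation. Wittig reaction of 2 with Ph3P=CHOMe (from (methoxymethyl)triphenylphosphonium chloride and KHMDS, THF) would give (3R)-7-methoxy-3-methylhepta-1,6-dien-3-ol F5 as an E/Z mixture. PPTS in CH2Cl2 should close it to (6R)-6-ethenyl-2-methoxy-6-methyloxane F6. TMSOTf and i-Pr2NEt at −20 °C would then eliminate the methoxy group and give 4.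

Further compounds

F1 | step 14 | (3R)-7,7-dibromo-3-methylhepta-1,6-dien-3-ol | BrC(Br)=CCC[C@@](C)(O)C=C
F2 | step 14 | homoheptaprenylzinc iodide (all-E) | CC(C)=CCC/C(C)=C/CC/C(C)=C/CC/C(C)=C/CC/C(C)=C/CC/C(C)=C/CC/C(C)=C/CC[Zn]I
F3 | step 14 | (3R,6Z,10E,14E,18E,22E,26E,30E)-7-bromo-3,11,15,19,23,27,31,35-octamethylhexatriaconta-1,6,10,14,18,22,26,30,34-nonaen-3-ol | CC(C)=CCC/C(C)=C/CC/C(C)=C/CC/C(C)=C/CC/C(C)=C/CC/C(C)=C/CC/C(C)=C/CC/C(Br)=C/CC[C@@](C)(O)C=C
F4 | step 17 | 5-[(1Z,3R,6E,10E,14E,18E,22E,26E,30E)-3-hydroxy-3,7,11,15,19,23,27,31,35-nonamethylhexatriaconta-1,6,10,14,18,22,26,30,34-nonaen-1-yl]-4-iodo-2,3-dimethylphenyl pivalate | CC(C)=CCC/C(C)=C/CC/C(C)=C/CC/C(C)=C/CC/C(C)=C/CC/C(C)=C/CC/C(C)=C/CC/C(C)=C/CC[C@@](C)(O)/C=C\c1cc(OC(=O)C(C)(C)C)c(C)c(C)c1I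
F5 | step 3 | (3R)-7-methoxy-3-methylhepta-1,6-dien-3-ol (E/Z mixture) | COC=CCC[C@@](C)(O)C=C
F6 | step 3 | (6R)-6-ethenyl-2-methoxy-6-methyloxane (both anomers) | COC1CCC[C@@](C)(O1)C=C
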